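**Retrosynthetic overview**
- Side chain: the C12–C13 bond comes from a B-alkyl Suzuki coupling of a C9 vinyl group with a (Z)-β-iodo enoate, which fixes the 13E geometry; the acid is unmasked last.
- C8=C17 methylene and C9–H: reductive 1,3-transposition (allylic diazene retro-ene) of a C17 allylic alcohol on a C8=C9 olefin.
- Ring B: intramolecular Diels–Alder reaction of a ring A vinylcyclohexene with an alkynoate tethered through the C2 oxygen; C5–H by hydrogenation once the tether is released.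
- Ring A and C2: bought as (4R,6R)-actinol; the carbinol is inverted in the Mitsunobu esterification that attaches the tether.
- Ring order: ring A (bought), then ring B (cycloaddition); the bridged lactone and the butenolide are temporary.

Assumption: (4R,6R)-actinol and but-2-yne-1,4-diol are taken as commercial; C-locants in the Why lines are labdane locants of the target (C11 on C9, C17 on C8), while names use systematic locants.

**Step 1**
Reactants: 1 (4R,6R)-4-hydroxy-2,2,6-trimethylcyclohexan-1-one (actinol)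
Product: 2 (4R,6R)-4-(tert-butyldimethylsilyloxy)-2,2,6-trimethylcyclohexan-1-one
Conditions: TBSCl, imidazole, DMF, rt
Reagents that add atoms: tert-butyldimethylsilyl chloride, CC(C)(C)[Si](C)(C)Cl
Why: Silyl ether protection of the secondary alcohol for the enolate chemistry; the bought carbinol centre (future C2, still opposite to the target) is not touched.

**Step 2**
Reactants: 2 (4R,6R)-4-(tert-butyldimethylsilyloxy)-2,2,6-trimethylcyclohexan-1-one
Product: 3 (4R)-4-(tert-butyldimethylsilyloxy)-2,6,6-trimethylcyclohex-1-en-1-yl trifluoromethanesulfonate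
Conditions: LiN(iPr)2 (LDA), THF, −78 → 0 °C; PhNTf2, −78 °C → rt; aq. NH4Cl
Reagents that add atoms: N-phenyl-bis(trifluoromethanesulfonimide), O=S(=O)(N(c1ccccc1)S(=O)(=O)C(F)(F)F)C(F)(F)F
Why: Enolate O-triflation; the ketone has a single α-hydrogen, so only one tetrasubstituted enol triflate can form, and the methyl-bearing stereocentre is deliberately erased.

**Step 3**
Reactants: 3 (4R)-4-(tert-butyldimethylsilyloxy)-2,6,6-trimethylcyclohex-1-en-1-yl trifluoromethanesulfonate
Product: 5 (1R)-3,5,5-trimethyl-4-vinylcyclohex-3-en-1-ol, via silyl diene 4 (not isolated)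
Conditions: CH2=CHSnBu3, Pd2(dba)3 (2.5 mol %), AsPh3 (20 mol %), NMP, 60 °C; then TBAF (3 equiv), THF, rt; aq. NH4Cl
Reagents that add atoms: tributyl(vinyl)stannane, C=C[Sn](CCCC)(CCCC)CCCC
Why: Stille cross-coupling of the hindered alkenyl triflate builds the ring A diene, and fluoride then cleaves the silyl ether and precipitates the tin residue; the carbinol centre stays (R).

**Step 4**
Reactants: 6 but-2-yne-1,4-diol
Product: 7 4-hydroxybut-2-yn-1-yl acetate
Conditions: Ac2O (1.0 equiv), pyridine (solvent), 0 °C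
Reagents that add atoms: acetic anhydride, CC(=O)OC(C)=O
Why: Statistical mono-acetylation of a symmetrical diol; recovered diol and diacetate are recycled.

**Step 5**
Reactants: 7 4-hydroxybut-2-yn-1-yl acetate
Product: 8 4-acetoxybut-2-ynoic acid
Conditions: TEMPO (10 mol %), PhI(OAc)2 (2.2 equiv), MeCN/H2O, rt
Reagents that add atoms: water, O
Why: TEMPO/PhI(OAc)2 oxidation takes the primary propargylic alcohol through the aldehyde hydrate to the acid without touching acetate or alkyne.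

**Step 6**
Reactants: 5 (1R)-3,5,5-trimethyl-4-vinylcyclohex-3-en-1-ol; 8 4-acetoxybut-2-ynoic acid
Product: 9 (1S)-3,5,5-trimethyl-4-vinylcyclohex-3-en-1-yl 4-acetoxybut-2-ynoate
Conditions: PPh3, DIAD, toluene, 0 °C → rt
Reagents that add atoms: none
Why: Mitsunobu esterification: the carboxylate displaces the activated alcohol by SN2 with inversion, so the bought (R) centre becomes the (S) ester, which has the C2 configuration of the target, while the dienophile is tethered to that oxygen.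

**Step 7**
Reactants: 9 (1S)-3,5,5-trimethyl-4-vinylcyclohex-3-en-1-yl 4-acetoxybut-2-ynoate
Product: 10 (7R,8aR)-2-(acetoxymethyl)-7-hydroxy-5,5,8a-trimethyl-3,5,6,7,8,8a-hexahydronaphthalene-1-carboxylic acid 1,7-lactone
Conditions: toluene (0.01 M), BHT (cat.), 160 °C, sealed tube
Reagents that add atoms: none
Why: Type 1 intramolecular Diels–Alder reaction forms ring B: the four-atom tether (C1, C2, O, C11) can deliver the alkynoate only to the diene face syn to the C2 oxygen, with the carbonyl-bearing carbon bonding to C10, so C2 dictates the C10 quaternary centre (methyl anti to the C2 oxygen) and the regiochemistry.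

**Step 8**
Reactants: 10 (7R,8aR)-2-(acetoxymethyl)-7-hydroxy-5,5,8a-trimethyl-3,5,6,7,8,8a-hexahydronaphthalene-1-carboxylic acid 1,7-lactone
Product: 12 (8R,9aR)-8-hydroxy-6,6,9a-trimethyl-4,6,7,8,9,9a-hexahydronaphtho[1,2-c]furan-1(3H)-one, via hydroxy lactone 11 (not isolated)
Conditions: K2CO3 (0.2 equiv), MeOH, 0 °C → rt
Reagents that add atoms: none
Why: Acetate methanolysis frees the C17 alkoxide, which sits cis to C11 across C8=C9 and attacks the strained bridged lactone (translactonisation), giving the unstrained butenolide and releasing the C2 hydroxyl; no stereocentre is involved.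

**Step 9**
Reactants: 12 (8R,9aR)-8-hydroxy-6,6,9a-trimethyl-4,6,7,8,9,9a-hexahydronaphtho[1,2-c]furan-1(3H)-one
Product: 13 (5aR,8R,9aR)-8-hydroxy-6,6,9a-trimethyl-4,5,5a,6,7,8,9,9a-octahydronaphtho[1,2-c]furan-1(3H)-one
Conditions: H2 (3 atm), 10% Pd/C, EtOAc, rt
Reagents that add atoms: none
Why: Heterogeneous catalytic hydrogenation of the trisubstituted C5=C6 bond from the face opposite the axial C10 methyl (as with 5-ene steroids) sets C5 and the trans ring fusion; the tetrasubstituted butenolide alkene is inert.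

**Step 10**
Reactants: 13 (5aR,8R,9aR)-8-hydroxy-6,6,9a-trimethyl-4,5,5a,6,7,8,9,9a-octahydronaphtho[1,2-c]furan-1(3H)-one
Product: 14 (5aR,8R,9aR)-6,6,9a-trimethyl-1,3,4,5,5a,6,7,8,9,9a-decahydronaphtho[1,2-c]furan-1,8-diol (anomer mixture)
Conditions: iBu2AlH (DIBAL, 2.5 equiv), CH2Cl2, −78 °C; aq. KNaC4H4O6 work-up
Reagents that add atoms: none
Why: Partial DIBAL reduction of the lactone stops at the lactol because the tetrahedral aluminate is stable at −78 °C; the neutral work-up avoids dehydration to the furan.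

**Step 11**
Reactants: 14 (5aR,8R,9aR)-6,6,9a-trimethyl-1,3,4,5,5a,6,7,8,9,9a-decahydronaphtho[1,2-c]furan-1,8-diol
Product: 16 (2R,4aR,8aR)-7-(hydroxymethyl)-4,4,8a-trimethyl-8-vinyl-1,2,3,4,4a,5,6,8a-octahydronaphthalen-2-ol, via hydroxy enal 15 (not isolated)
Conditions: Ph3PCH3Br (4 equiv), KOtBu, THF, 0 °C → rt
Reagents that add atoms: methyltriphenylphosphonium bromide, C[P+](c1ccccc1)(c1ccccc1)c1ccccc1.[Br-]
Why: Wittig methylenation of the lactol through its open hydroxy enal form puts C12 on C9 as a vinyl group and leaves the C17 allylic alcohol free.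

**Step 12**
Reactants: 8 4-acetoxybut-2-ynoic acid
Product: 17 2-(trimethylsilyl)ethyl 4-acetoxybut-2-ynoate
Conditions: Me3SiCH2CH2OH, DCC, DMAP (5 mol %), CH2Cl2, 0 °C
Reagents that add atoms: 2-(trimethylsilyl)ethanol, C[Si](C)(C)CCO
Why: Steglich esterification gives a fluoride-labile ester that is orthogonal to the acetate.

**Step 13**
Reactants: 17 2-(trimethylsilyl)ethyl 4-acetoxybut-2-ynoate
Product: 18 2-(trimethylsilyl)ethyl (2Z)-4-acetoxy-3-iodobut-2-enoate
Conditions: NaI, AcOH, 70 °C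
Reagents that add atoms: sodium iodide, [Na+].[I-]
Why: Conjugate hydroiodination of the ynoate (iodide addition, then protonation of the allenolate; net anti addition) gives the (Z)-β-iodo enoate with iodine cis to the ester.

**Step 14**
Reactants: 16 (2R,4aR,8aR)-7-(hydroxymethyl)-4,4,8a-trimethyl-8-vinyl-1,2,3,4,4a,5,6,8a-octahydronaphthalen-2-ol; 18 2-(trimethylsilyl)ethyl (2Z)-4-acetoxy-3-iodobut-2-enoate
Product: 20 2-(trimethylsilyl)ethyl (2E)-3-(acetoxymethyl)-5-[(4aR,7R,8aR)-7-hydroxy-2-(hydroxymethyl)-5,5,8a-trimethyl-3,4,4a,5,6,7,8,8a-octahydronaphthalen-1-yl]pent-2-enoate, via trisboryl adduct 19 (not isolated)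
Conditions: 9-BBN (3.3 equiv), THF, 0 → 40 °C; then 18, Pd(dppf)Cl2 (5 mol %), AsPh3 (10 mol %), Cs2CO3, DMF/H2O, rt
Reagents that add atoms: none
Why: 9-BBN hydroborates only the terminal vinyl group (boron on C12; the tetrasubstituted C8=C9 bond is inert; the two hydroxyls are carried as borinates), and the B-alkyl Suzuki–Miyaura coupling proceeds with retention at the alkenyl iodide, so C12 ends cis to the ester, which is the 13E geometry.

**Step 15**
Reactants: 20 2-(trimethylsilyl)ethyl (2E)-3-(acetoxymethyl)-5-[(4aR,7R,8aR)-7-hydroxy-2-(hydroxymethyl)-5,5,8a-trimethyl-3,4,4a,5,6,7,8,8a-octahydronaphthalen-1-yl]pent-2-enoate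
Product: 23 2-(trimethylsilyl)ethyl (2E)-3-(acetoxymethyl)-5-[(1R,4aR,7R,8aR)-7-hydroxy-5,5,8a-trimethyl-2-methylidenedecahydronaphthalen-1-yl]pent-2-enoate, via sulfonylhydrazine adduct 21 (not isolated), via allylic diazene 22 (not isolated)
Conditions: 2-nitrobenzenesulfonylhydrazide (NBSH, 1.2 equiv), PPh3, DEAD, THF, −30 °C, 2 h; then rt
Reagents that add atoms: none
Why: Myers reductive 1,3-transposition: Mitsunobu displacement of the primary allylic alcohol (the secondary C2 alcohol is much slower at −30 °C), loss of sulfinic acid, then retro-ene (sigmatropic) loss of N2 from the monoalkyl diazene, which delivers hydrogen to C9 on the face anti to the axial C10 methyl and moves the alkene to C8=C17.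

**Step 16**
Reactants: 23 2-(trimethylsilyl)ethyl (2E)-3-(acetoxymethyl)-5-[(1R,4aR,7R,8aR)-7-hydroxy-5,5,8a-trimethyl-2-methylidenedecahydronaphthalen-1-yl]pent-2-enoate
Product: 24 (2E)-3-(acetoxymethyl)-5-[(1R,4aR,7R,8aR)-7-hydroxy-5,5,8a-trimethyl-2-methylidenedecahydronaphthalen-1-yl]pent-2-enoic acid (CNP0292310.2)
Conditions: TBAF (2.5 equiv), THF, 0 °C → rt; dilute HCl to pH 4
Reagents that add atoms: none
Why: Fluoride-triggered β-elimination of the 2-(trimethylsilyl)ethyl ester frees the acid without hydrolysing the allylic acetate.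

**Compound list**
1 | (4R,6R)-4-hydroxy-2,2,6-trimethylcyclohexan-1-one (actinol) | O=C1C(C)(C)C[C@H](O)C[C@H]1C | starting material
2 | (4R,6R)-4-(tert-butyldimethylsilyloxy)-2,2,6-trimethylcyclohexan-1-one | O=C1C(C)(C)C[C@H](O[Si](C)(C)C(C)(C)C)C[C@H]1C | intermediate
3 | (4R)-4-(tert-butyldimethylsilyloxy)-2,6,6-trimethylcyclohex-1-en-1-yl trifluoromethanesulfonate | CC1=C(OS(=O)(=O)C(F)(F)F)C(C)(C)C[C@H](O[Si](C)(C)C(C)(C)C)C1 | intermediate
4 | tert-butyldimethylsilyl ether of (1R)-3,5,5-trimethyl-4-vinylcyclohex-3-en-1-ol (formed in the flask) | CC1=C(C=C)C(C)(C)C[C@H](O[Si](C)(C)C(C)(C)C)C1 | intermediate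
5 | (1R)-3,5,5-trimethyl-4-vinylcyclohex-3-en-1-ol | CC1=C(C=C)C(C)(C)C[C@H](O)C1 | intermediate
6 | but-2-yne-1,4-diol | OCC#CCO | starting material
7 | 4-hydroxybut-2-yn-1-yl acetate | CC(=O)OCC#CCO | intermediate
8 | 4-acetoxybut-2-ynoic acid | CC(=O)OCC#CC(=O)O | intermediate
9 | (1S)-3,5,5-trimethyl-4-vinylcyclohex-3-en-1-yl 4-acetoxybut-2-ynoate | CC1=C(C=C)C(C)(C)C[C@@H](OC(=O)C#CCOC(C)=O)C1 | intermediate
10 | (7R,8aR)-2-(acetoxymethyl)-7-hydroxy-5,5,8a-trimethyl-3,5,6,7,8,8a-hexahydronaphthalene-1-carboxylic acid 1,7-lactone (bridged; lactone oxygen and C1–C8a bond cis on the hydroxylated ring) | CC(=O)OCC=1CC=C2C(C)(C)C[C@@H](O3)C[C@@]2(C)C=1C3=O | intermediate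
11 | (7R,8aR)-7-hydroxy-2-(hydroxymethyl)-5,5,8a-trimethyl-3,5,6,7,8,8a-hexahydronaphthalene-1-carboxylic acid 1,7-lactone (formed in the flask) | OCC=1CC=C2C(C)(C)C[C@@H](O3)C[C@@]2(C)C=1C3=O | intermediate
12 | (8R,9aR)-8-hydroxy-6,6,9a-trimethyl-4,6,7,8,9,9a-hexahydronaphtho[1,2-c]furan-1(3H)-one | O1CC=2CC=C3C(C)(C)C[C@@H](O)C[C@@]3(C)C=2C1=O | intermediate
13 | (5aR,8R,9aR)-8-hydroxy-6,6,9a-trimethyl-4,5,5a,6,7,8,9,9a-octahydronaphtho[1,2-c]furan-1(3H)-one | O1CC=2CC[C@@H]3C(C)(C)C[C@@H](O)C[C@@]3(C)C=2C1=O | intermediate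
14 | (5aR,8R,9aR)-6,6,9a-trimethyl-1,3,4,5,5a,6,7,8,9,9a-decahydronaphtho[1,2-c]furan-1,8-diol (anomer mixture) | O1CC=2CC[C@@H]3C(C)(C)C[C@@H](O)C[C@@]3(C)C=2C1O | intermediate
15 | (4aR,7R,8aR)-7-hydroxy-2-(hydroxymethyl)-5,5,8a-trimethyl-3,4,4a,5,6,7,8,8a-octahydronaphthalene-1-carbaldehyde (formed in the flask) | OCC=1CC[C@@H]2C(C)(C)C[C@@H](O)C[C@@]2(C)C=1C=O | intermediate
16 | (2R,4aR,8aR)-7-(hydroxymethyl)-4,4,8a-trimethyl-8-vinyl-1,2,3,4,4a,5,6,8a-octahydronaphthalen-2-ol | OCC=1CC[C@@H]2C(C)(C)C[C@@H](O)C[C@@]2(C)C=1C=C | intermediate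
17 | 2-(trimethylsilyl)ethyl 4-acetoxybut-2-ynoate | CC(=O)OCC#CC(=O)OCC[Si](C)(C)C | intermediate
18 | 2-(trimethylsilyl)ethyl (2Z)-4-acetoxy-3-iodobut-2-enoate | I/C(COC(C)=O)=C\C(=O)OCC[Si](C)(C)C | intermediate
19 | B-alkyl-9-BBN adduct of 16 at the terminal vinyl carbon, both hydroxyls as 9-BBN borinates (formed in the flask) | C1CCC2CCCC1B2OCC=3CC[C@@H]4C(C)(C)C[C@@H](OB5C6CCCC5CCC6)C[C@@]4(C)C=3CCB7C8CCCC7CCC8 | intermediate
20 | 2-(trimethylsilyl)ethyl (2E)-3-(acetoxymethyl)-5-[(4aR,7R,8aR)-7-hydroxy-2-(hydroxymethyl)-5,5,8a-trimethyl-3,4,4a,5,6,7,8,8a-octahydronaphthalen-1-yl]pent-2-enoate | OCC=1CC[C@@H]2C(C)(C)C[C@@H](O)C[C@@]2(C)C=1CC/C(=C\C(=O)OCC[Si](C)(C)C)COC(C)=O | intermediate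
21 | N-allylic N-(2-nitrobenzenesulfonyl)hydrazine from 20 (formed in the flask) | NN(CC=1CC[C@@H]2C(C)(C)C[C@@H](O)C[C@@]2(C)C=1CC/C(=C\C(=O)OCC[Si](C)(C)C)COC(C)=O)S(=O)(=O)c1ccccc1[N+](=O)[O-] | intermediate
22 | allylic monoalkyl diazene from 21 (formed in the flask) | N=NCC=1CC[C@@H]2C(C)(C)C[C@@H](O)C[C@@]2(C)C=1CC/C(=C\C(=O)OCC[Si](C)(C)C)COC(C)=O | intermediate
23 | 2-(trimethylsilyl)ethyl (2E)-3-(acetoxymethyl)-5-[(1R,4aR,7R,8aR)-7-hydroxy-5,5,8a-trimethyl-2-methylidenedecahydronaphthalen-1-yl]pent-2-enoate | C=C1CC[C@@H]2C(C)(C)C[C@@H](O)C[C@@]2(C)[C@@H]1CC/C(=C\C(=O)OCC[Si](C)(C)C)COC(C)=O | intermediate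
24 | (2E)-3-(acetoxymethyl)-5-[(1R,4aR,7R,8aR)-7-hydroxy-5,5,8a-trimethyl-2-methylidenedecahydronaphthalen-1-yl]pent-2-enoic acid (16-acetoxy-2-hydroxy-ent-labda-8(17),13E-dien-15-oic acid; labdane 2R,5R,9R,10R) | C=C1CC[C@@H]2C(C)(C)C[C@@H](O)C[C@@]2(C)[C@@H]1CC/C(=C\C(=O)O)COC(C)=O | target

**Step count**
Total: 16 steps. Longest linear sequence: 12 steps (1 → 24 through steps 1, 2, 3, 6, 7, 8, 9, 10, 11, 14, 15, 16).

**Steps most likely to fail**

Step 7 (intramolecular Diels–Alder). The ester must reach its s-cis form, ring A must place the C2 oxygen axial, and the diene is hindered, so the dienyne may decompose before it cyclises. Fallback, setting out from 5: Mitsunobu inversion with 4-nitrobenzoic acid (PPh3, DIAD) gives (1S)-3,5,5-trimethyl-4-vinylcyclohex-3-en-1-yl 4-nitrobenzoate F3. Heating it neat at 130 °C with commercial methyl 4-hydroxybut-2-ynoate gives, by intermolecular Diels–Alder reaction with the ester carbon on C9, the hydroxy ester adduct F4. Its cis γ-hydroxy ester closes in the flask to the butenolide 4-nitrobenzoate F5. Facial control is then only substrate-based, so the C10 epimers must be separated. K2CO3/MeOH removes the nitrobenzoate and the route is rejoined at 12.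

Step 15 (reductive transposition). The Mitsunobu step must discriminate the primary allylic alcohol from the C2 alcohol, and the displacement is at a crowded allylic carbon. Fallback, setting out from 20: MnO2 in CH2Cl2 oxidises only the allylic alcohol to the enal F6, and TsNHNH2 converts it into the tosylhydrazone F7. Catecholborane, then NaOAc·3H2O in refluxing CHCl3, reduces it through the allylic tosylhydrazine F8 to the same diazene 22, which collapses to 23.

Step 6 (Mitsunobu esterification). Elimination to a triene and addition of the phosphine to the ynoic acid can compete. Fallback, setting out from 5: MsCl and Et3N give (1R)-3,5,5-trimethyl-4-vinylcyclohex-3-en-1-yl methanesulfonate F1. This is displaced with inversion by caesium 4-acetoxybut-2-ynoate F2 (from 8 and Cs2CO3) in DMF at 50 °C, returning at 9.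

**Further compounds**
F1 | step 6 | (1R)-3,5,5-trimethyl-4-vinylcyclohex-3-en-1-yl methanesulfonate | CC1=C(C=C)C(C)(C)C[C@H](OS(C)(=O)=O)C1
F2 | step 6 | caesium 4-acetoxybut-2-ynoate | [Cs+].CC(=O)OCC#CC(=O)[O-]
F3 | step 7 | (1S)-3,5,5-trimethyl-4-vinylcyclohex-3-en-1-yl 4-nitrobenzoate | CC1=C(C=C)C(C)(C)C[C@@H](OC(=O)c2ccc(cc2)[N+](=O)[O-])C1
F4 | step 7 | methyl (7R,8aR)-2-(hydroxymethyl)-5,5,8a-trimethyl-7-(4-nitrobenzoyloxy)-3,5,6,7,8,8a-hexahydronaphthalene-1-carboxylate (formed in the flask) | OCC=1CC=C2C(C)(C)C[C@@H](OC(=O)c3ccc(cc3)[N+](=O)[O-])C[C@@]2(C)C=1C(=O)OC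
F5 | step 7 | (8R,9aR)-6,6,9a-trimethyl-1-oxo-1,3,4,6,7,8,9,9a-octahydronaphtho[1,2-c]furan-8-yl 4-nitrobenzoate | O1CC=2CC=C3C(C)(C)C[C@@H](OC(=O)c4ccc(cc4)[N+](=O)[O-])C[C@@]3(C)C=2C1=O
F6 | step 15 | 2-(trimethylsilyl)ethyl (2E)-3-(acetoxymethyl)-5-[(4aR,7R,8aR)-2-formyl-7-hydroxy-5,5,8a-trimethyl-3,4,4a,5,6,7,8,8a-octahydronaphthalen-1-yl]pent-2-enoate | O=CC=1CC[C@@H]2C(C)(C)C[C@@H](O)C[C@@]2(C)C=1CC/C(=C\C(=O)OCC[Si](C)(C)C)COC(C)=O
F7 | step 15 | 4-methylbenzenesulfonylhydrazone of F6 | Cc1ccc(cc1)S(=O)(=O)NN=CC=1CC[C@@H]2C(C)(C)C[C@@H](O)C[C@@]2(C)C=1CC/C(=C\C(=O)OCC[Si](C)(C)C)COC(C)=O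
F8 | step 15 | allylic N'-(4-methylbenzenesulfonyl)hydrazine from F7 (formed in the flask) | Cc1ccc(cc1)S(=O)(=O)NNCC=1CC[C@@H]2C(C)(C)C[C@@H](O)C[C@@]2(C)C=1CC/C(=C\C(=O)OCC[Si](C)(C)C)COC(C)=O
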